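- Our closed, stirred vessel holds a racemic substrate, a single-handed free catalyst, a coupling partner in excess and two impurities, and the earlier runs ash and elm each end with less left-handed substrate than right-handed substrate .

| flask | left-handed substrate | right-handed substrate | coupling partner | protic impurity | free catalyst | stray impurity | remark | time |
|---|---|---|---|---|---|---|---|---|
| ash | 10 mM | 10 mM | 3 equiv | 5 mM | 1.3 mol% | 50 µM | run made earlier |  |
| elm | 10 mM | 10 mM | 3 equiv | 5 mM | 1.3 mol% | 110 µM | run made earlier |  |
| ochre | 10 mM | 10 mM | 3.00 equiv | 5.00 mM | 1.3 mol% | 77 µM |  | 10 d |
| violet | 10 mM | 10 mM | 3.00 equiv | 5.00 mM | 1.3 mol% | 40 µM |  | 10 d |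

- ash (time / d: right-handed substrate / %, left-handed substrate / %): 1.25: 50.2, 44.5; 4.00: 48.3, 38.1; 6.00: 46.0, 33.7; 10.0: 44.9, 23.5
- elm (time / d: right-handed substrate / %, left-handed substrate / %): 2.50: 50.0, 49.1; 5.00: 49.0, 46.6; 8.00: 48.3, 44.6; 10.0: 47.7, 40.6

(standard deviation of a reading: 1 percentage point)

- which of the two ends with the higher excess of right-handed substrate over left-handed substrate among what is left of the two ("neither" if they lie within 2 percentage points) (ochre / violet / neither)
- excess of right-handed substrate over left-handed substrate among what is left of the two at the end, ochre
- excess of right-handed substrate over left-handed substrate among what is left of the two at the end, violet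

- free catalyst is single-handed; left-handed substrate and right-handed substrate are mirror images of each other, charged as a racemate, each of them at the stated concentration
- steps that have been proposed: free catalyst + left-handed substrate <-> catalyst intermediate A; free catalyst + right-handed substrate <-> catalyst intermediate B; coupling partner + catalyst intermediate A -> free catalyst + left-handed product; coupling partner + catalyst intermediate B -> free catalyst + right-handed product; left-handed product <-> right-handed product; free catalyst + stray impurity -> spent catalyst; coupling partner + protic impurity -> quenched reagent
- an excess is the difference of the two amounts in percent of their sum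
- an excess is below zero if the other one leads

- The catalyst charge is 130 µM, and [stray impurity] runs from 40 µM to 110 µM across the flasks, below that charge, so the proposed one-for-one step to spent catalyst may remove that amount of it.
- Ochre's [working catalyst] 53.0 µM, the catalyst charged less the stray impurity charged, compares with 90.0 µM in violet, 80.0 µM in ash and 20.0 µM in elm.
- If this sets the rate, ln(starting share/final share) of left-handed substrate should scale with it. Ash gives 0.755 and elm 0.208, a ratio of 3.63 against 4.00 in working catalyst, and elm's small loss makes its reading the weaker one.
- Objection: catalyst dying slowly during the run shows as a sagging rate. Ash gives 0.0932 d⁻¹ up to 1.25 d, 0.0680 d⁻¹ up to 4.00 d and 0.0755 d⁻¹ up to 10.0 d, and a scatter of 1 percentage point weighs heaviest on the earliest of these, so we read no steady sag and treat the decay as pseudo-first-order.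
- Objection: protic impurity takes 5.00 mM of the 30.0 mM coupling partner. Ash, elm, ochre and violet carry the same charges of both, so we leave this out of the comparison.
- Objection: the selectivity factor is loose, at 7.02 in ash and 4.42 in elm. We take ash, whose loss is larger.
- Scaling ash gives us left-handed substrate at 30.3% in ochre and 21.4% in violet. With right-handed substrate at 46.6% and 44.3%, our excesses are 21.1% and 34.9%, a gap of 14 points against the margin of 2 points.
- The forecast, on the ash and elm comparison (“That ratio of 4 matches”), names violet, with 21% (16% to 26%) for ochre and 34% (29% to 39%) for violet. Our violet figure stands 0.90 points above it.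
- The flasks give 18.8% for ochre and 31.3% for violet, so violet ends higher, as forecast.

    free catalyst + left-handed substrate ⇌ catalyst intermediate A (K = 160 M⁻¹, k = 1.34 M⁻¹ s⁻¹)
    free catalyst + right-handed substrate ⇌ catalyst intermediate B (K = 110 M⁻¹, k = 1.91 M⁻¹ s⁻¹)
    coupling partner + catalyst intermediate A → free catalyst + left-handed product (k = 0.00919 M⁻¹ s⁻¹)
    coupling partner + catalyst intermediate B → free catalyst + right-handed product (k = 0.00216 M⁻¹ s⁻¹)
    left-handed product ⇌ right-handed product (k = 9.56 × 10⁻⁶ s⁻¹)
    free catalyst + stray impurity → spent catalyst (k = 61.8 M⁻¹ s⁻¹)
    coupling partner + protic impurity → quenched reagent (k = 6.62 × 10⁻⁴ M⁻¹ s⁻¹)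

- At 10.0 d, spent catalyst stands at 59.2% in ochre and 30.8% in violet. Ochre's intermediates and free catalyst together hold 40.8%, which is our 53.0 µM of 130 µM. A neighbour flask, the same as ochre but charged with 5.2 mol% of free catalyst, has [working catalyst] 443 µM, or 8.36 times ochre's. Scaling ochre's final logarithm, 0.459, gives 3.83, and so 1.09% left-handed substrate. That neighbour ends with 1.16% left-handed substrate and an excess of 91.5%.

Readings and results are simulated with constants of no real substance, and the scatter is random.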